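**Retrosynthetic overview**
1. The C3–C(=O) bond is made last by carbonylative α-aroylation of (R)-β-(3,4-dimethoxybenzyl)-γ-butyrolactone with an O-silylated 4-bromo-2-methoxyphenol and CO; C3 settles trans to C4, giving the (3S,4R) target.
2. The lactone, the only ring built in the route, comes from an enantioselective Baeyer–Villiger ring expansion of prochiral 3-(3,4-dimethoxybenzyl)cyclobutanone; the 1,2-shift of one enantiotopic CH2 from carbon to oxygen sets C4 (R).
3. The cyclobutanone comes from a nickel-catalysed aryl–alkyl cross-electrophile coupling of 4-bromo-1,2-dimethoxybenzene with ketal-protected 3-(bromomethyl)cyclobutanone.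
4. Both arenes derive from catechol through one intermediate, 4-bromo-2-methoxyphenol, which is O-methylated for the benzyl ring and O-silylated for the aroyl ring.
5. Ring order: the arenes and the cyclobutane are bought; cyclobutanone → γ-lactone is the single ring-forming event.

Assumption: 3-(bromomethyl)cyclobutan-1-one is bought as its ethylene ketal, 2-(bromomethyl)-5,8-dioxaspiro[3.4]octane (the ketal is a protecting group).

**Route**

Step 1
Reactants: 1 catechol (benzene-1,2-diol)
Product: 2 guaiacol (2-methoxyphenol)
Conditions: MeI (1.0 equiv), K2CO3 (1.0 equiv), acetone, 56 °C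
Reagents that add atoms: iodomethane, CI
Why: Williamson ether synthesis in which the more acidic, internally hydrogen-bonded catechol monoanion is alkylated in preference to guaiacol, and veratrole (neutral) and catechol (water-soluble) are removed by extraction and distillation.

Step 2
Reactants: 2 guaiacol
Product: 3 4-bromo-2-methoxyphenol
Conditions: NBS (1.0 equiv), MeCN, 0 °C
Reagents that add atoms: N-bromosuccinimide, O=C1CCC(=O)N1Br
Why: Electrophilic aromatic bromination in which the free OH, the stronger donor, directs bromine to its para position.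

Step 3
Reactants: 3 4-bromo-2-methoxyphenol
Product: 4 4-bromo-1,2-dimethoxybenzene
Conditions: MeI (1.5 equiv), K2CO3 (1.5 equiv), acetone, 56 °C
Reagents that add atoms: iodomethane, CI
Why: Williamson ether synthesis on the only remaining acidic OH.

Step 4
Reactants: 4 4-bromo-1,2-dimethoxybenzene; 5 2-(bromomethyl)-5,8-dioxaspiro[3.4]octane
Product: 7 3-(3,4-dimethoxybenzyl)cyclobutan-1-one, via ketal-protected coupling product 6 (not isolated)
Conditions: NiBr2·DME (10 mol%), 4,4′-di-tert-butyl-2,2′-bipyridine (10 mol%), NaI (25 mol%), pyridine (10 mol%), Zn dust (2 equiv), DMPU, 60 °C; then 2 M HCl, THF, 45 °C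
Reagents that add atoms: water, O
Why: Nickel-catalysed reductive cross-electrophile coupling in which zerovalent nickel adds to the aryl C–Br bond and the primary alkyl bromide enters as a radical, the ketal keeping the four-membered ring free of a carbonyl that would speed radical ring opening, followed by acetal hydrolysis to the achiral ketone.

Step 5
Reactants: 7 3-(3,4-dimethoxybenzyl)cyclobutan-1-one
Product: 8 (R)-4-(3,4-dimethoxybenzyl)dihydrofuran-2(3H)-one
Conditions: (R)-selective Baeyer–Villiger monooxygenase (cyclohexanone monooxygenase family, chosen from an enantiocomplementary panel), glucose dehydrogenase, NADP+ (cat.), D-glucose, air, Tris buffer pH 8.0, 5% MeOH, 25 °C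
Reagents that add atoms: dioxygen, O=O
Why: Enzymatic Baeyer–Villiger oxidation, a ring expansion by 1,2-shift of carbon to oxygen, in which the flavin peroxide adds to the prochiral ketone and the active site holds only one of the two enantiotopic ring CH2 groups antiperiplanar to the O–O bond, so that its migration fixes C4 as R.

Step 6
Reactants: 3 4-bromo-2-methoxyphenol
Product: 9 tert-butyl(4-bromo-2-methoxyphenoxy)dimethylsilane
Conditions: TBSCl (1.1 equiv), imidazole (1.5 equiv), DMF, 25 °C
Reagents that add atoms: tert-butyldimethylsilyl chloride, CC(C)(C)[Si](C)(C)Cl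
Why: Standard O-silylation of a phenol, which masks the acidic OH for the organozinc and palladium chemistry of the last step.

Step 7
Reactants: 8 (R)-4-(3,4-dimethoxybenzyl)dihydrofuran-2(3H)-one; 9 tert-butyl(4-bromo-2-methoxyphenoxy)dimethylsilane
Product: 12 (3S,4R)-4-(3,4-dimethoxybenzyl)-3-(4-hydroxy-3-methoxybenzoyl)dihydrofuran-2(3H)-one, via zinc enolate of the lactone 10 (not isolated), via zinc chelate of the silylated keto lactone 11 (not isolated)
Conditions: TMPZnCl·LiCl (2.2 equiv), THF, 25 °C; then 9 (1.1 equiv), Pd(OAc)2 (5 mol%), Xantphos (6 mol%), CO (3 bar), 65 °C; then AcOH, TBAF, THF, 0 °C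
Reagents that add atoms: carbon monoxide, [C-]#[O+]
Why: Proposed new method: carbonylative α-aroylation of a non-stabilised lactone zinc enolate, in which zerovalent palladium adds to the C–Br bond of 9, CO inserts to give an aroyl complex of divalent palladium, transmetalation with 10 and reductive elimination form the C3–C(=O) bond, the second equivalent of the hindered zinc amide (too bulky to trap the aroyl–palladium) converts the product into chelate 11 so that it neither quenches 10 nor is acylated twice, and buffered fluoride then frees the phenol while protonation of the epimerisable C3 gives the more stable 3,4-trans (3S) isomer under control of the fixed C4 centre; the closest known reactions are the palladium-catalysed carbonylative α-arylation of ketones and oxindoles, the α-arylation of esters zincated in situ with TMPZnCl·LiCl, and the carbonylative Negishi coupling.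

**Compound list**
1 | catechol (benzene-1,2-diol) | Oc1ccccc1O | starting material
2 | guaiacol (2-methoxyphenol) | COc1ccccc1O | intermediate
3 | 4-bromo-2-methoxyphenol | COc1cc(Br)ccc1O | intermediate
4 | 4-bromo-1,2-dimethoxybenzene | COc1ccc(Br)cc1OC | intermediate
5 | 2-(bromomethyl)-5,8-dioxaspiro[3.4]octane (ethylene ketal of 3-(bromomethyl)cyclobutan-1-one) | BrCC1CC2(C1)OCCO2 | starting material
6 | 2-(3,4-dimethoxybenzyl)-5,8-dioxaspiro[3.4]octane | COc1ccc(CC2CC3(C2)OCCO3)cc1OC | intermediate
7 | 3-(3,4-dimethoxybenzyl)cyclobutan-1-one | COc1ccc(CC2CC(=O)C2)cc1OC | intermediate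
8 | (R)-4-(3,4-dimethoxybenzyl)dihydrofuran-2(3H)-one | O=C1OC[C@H](Cc2ccc(OC)c(OC)c2)C1 | intermediate
9 | tert-butyl(4-bromo-2-methoxyphenoxy)dimethylsilane | COc1cc(Br)ccc1O[Si](C)(C)C(C)(C)C | intermediate
10 | chlorozinc enolate of 8 (drawn O-bound), (R)-configured at C4 | Cl[Zn]OC1=C[C@@H](Cc2ccc(OC)c(OC)c2)CO1 | intermediate
11 | chlorozinc (Z)-enolate chelate of (4R)-3-[4-(tert-butyldimethylsilyloxy)-3-methoxybenzoyl]-4-(3,4-dimethoxybenzyl)dihydrofuran-2(3H)-one | Cl[Zn]O/C(c1ccc(O[Si](C)(C)C(C)(C)C)c(OC)c1)=C2\C(=O)OC[C@@H]2Cc3ccc(OC)c(OC)c3 | intermediate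
12 | (3S,4R)-4-(3,4-dimethoxybenzyl)-3-(4-hydroxy-3-methoxybenzoyl)dihydrofuran-2(3H)-one | COc1cc(C(=O)[C@H]2C(=O)OC[C@@H]2Cc2ccc(OC)c(OC)c2)ccc1O | target

**Step count and risks**
Total step count: 7. Longest linear sequence: 6 (steps 1, 2, 3, 4, 5, 7).

The three steps most likely to fail:

Step 7 (proposed new carbonylative aroylation). The risks are direct, CO-free α-arylation of the enolate, slow oxidative addition of the electron-rich bromide under CO, and incomplete zincation of the lactone. The fallback uses known chemistry, sets out from 9 and 8, and comes back at 12. Compound 9 is lithiated (n-BuLi, THF, −78 °C) and formylated with DMF to 4-(tert-butyldimethylsilyloxy)-3-methoxybenzaldehyde F5. The lithium enolate of 8 (LiN(SiMe3)2, THF, −78 °C) adds to F5 anti to the benzyl group to give the trans aldol (3S,4R)-3-{[4-(tert-butyldimethylsilyloxy)-3-methoxyphenyl](hydroxy)methyl}-4-(3,4-dimethoxybenzyl)dihydrofuran-2(3H)-one F6 as a mixture of carbinol epimers. Dess–Martin periodinane oxidises F6 to (3S,4R)-3-[4-(tert-butyldimethylsilyloxy)-3-methoxybenzoyl]-4-(3,4-dimethoxybenzyl)dihydrofuran-2(3H)-one F7, and TBAF/AcOH then gives 12.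

Step 5 (enantioselective ring expansion). The risk is that the enzyme at hand gives insufficient ee or the wrong antipode with the dimethoxybenzyl substrate; the hand is checked by chiral HPLC and rotation against the known (R)-lactone. The fallback sets out from 7 and comes back at 8. Enantioselective deprotonation of 7 with lithium bis[(R)-1-phenylethyl]amide or its antipode (whichever gives the R series), with Et3SiCl present in the flask (THF, −100 °C), gives (R)-{[3-(3,4-dimethoxybenzyl)cyclobut-1-en-1-yl]oxy}triethylsilane F3. Ozonolysis of the enol ether double bond (O3 titrated, CH2Cl2/MeOH, −78 °C) followed by NaBH4 gives (R)-3-(3,4-dimethoxybenzyl)-4-hydroxybutanoic acid F4, which closes to 8 with TsOH.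

Step 4 (aryl–alkyl cross-electrophile coupling). The risks are biaryl formation, reduction of the β-branched alkyl bromide and slow reaction of the electron-rich aryl bromide. The fallback sets out from 4 and comes back at 7. The Grignard reagent of 4 (Mg, THF) is coupled with allyl bromide to give 4-allyl-1,2-dimethoxybenzene F1. A [2+2] cycloaddition with dichloroketene (Cl3CCOCl, activated Zn, Et2O, sonication) gives 2,2-dichloro-3-(3,4-dimethoxybenzyl)cyclobutan-1-one F2, and Zn in AcOH (60 °C) removes both chlorines to give 7.

**Further compounds**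
F1 | step 4 | 4-allyl-1,2-dimethoxybenzene | C=CCc1ccc(OC)c(OC)c1
F2 | step 4 | 2,2-dichloro-3-(3,4-dimethoxybenzyl)cyclobutan-1-one (racemic) | COc1ccc(CC2CC(=O)C2(Cl)Cl)cc1OC
F3 | step 5 | (R)-{[3-(3,4-dimethoxybenzyl)cyclobut-1-en-1-yl]oxy}triethylsilane | CC[Si](CC)(CC)OC1=C[C@H](Cc2ccc(OC)c(OC)c2)C1
F4 | step 5 | (R)-3-(3,4-dimethoxybenzyl)-4-hydroxybutanoic acid | OC(=O)C[C@H](CO)Cc1ccc(OC)c(OC)c1
F5 | step 7 | 4-(tert-butyldimethylsilyloxy)-3-methoxybenzaldehyde | COc1cc(C=O)ccc1O[Si](C)(C)C(C)(C)C
F6 | step 7 | (3S,4R)-3-{[4-(tert-butyldimethylsilyloxy)-3-methoxyphenyl](hydroxy)methyl}-4-(3,4-dimethoxybenzyl)dihydrofuran-2(3H)-one (carbinol epimers) | COc1cc(C(O)[C@H]2C(=O)OC[C@@H]2Cc2ccc(OC)c(OC)c2)ccc1O[Si](C)(C)C(C)(C)C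
F7 | step 7 | (3S,4R)-3-[4-(tert-butyldimethylsilyloxy)-3-methoxybenzoyl]-4-(3,4-dimethoxybenzyl)dihydrofuran-2(3H)-one | COc1cc(C(=O)[C@H]2C(=O)OC[C@@H]2Cc2ccc(OC)c(OC)c2)ccc1O[Si](C)(C)C(C)(C)C
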